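**Assumption:** Vogelin E has no stereocentre, so "single enantiomer" is taken to mean the single (2E)-alkene isomer; this geometry is the only stereochemical element to control.

## Retrosynthetic overview

1. Vogelin E (8) ⇐ global deacetylation of triacetate 7.
2. 7 ⇐ key step: Pd-catalysed SN2′ (1,4) arylative opening of isoprene monoxide (6) by arylboronate 5. This forms the C3′–CH2 bond and the (E)-allylic alcohol in its final oxidation state in one operation, with no prenylation/SeO2 sequence.
3. 5 ⇐ Miyaura borylation of 3′-bromogenistein triacetate (4) ⇐ 3′-bromogenistein (3).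
4. 3 ⇐ one-pot Friedel–Crafts acylation / C1 annulation of phloroglucinol (1) with 3-bromo-4-hydroxyphenylacetic acid (2), with no 3-iodochromone Suzuki coupling.
5. Ring order: A and B rings are purchased; the pyranone C ring is the only ring formed (step 1).

## Route

**Step 1**
Reactants: 1, phloroglucinol (anhydrous); 2, 3-bromo-4-hydroxyphenylacetic acid
Product: 3, 3-(3-bromo-4-hydroxyphenyl)-5,7-dihydroxy-4H-chromen-4-one (3′-bromogenistein)
Conditions: BF3·OEt2 (neat), 85 °C; then DMF, MsCl, 0 → 70 °C, one pot; aq. NaOAc work-up
Reagents that add atoms: N,N-dimethylformamide, CN(C)C=O (supplies C-2 and its H)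
Why: Friedel–Crafts C-acylation of the symmetric, electron-rich phloroglucinol gives the 2,4,6-trihydroxydeoxybenzoin as its BF2 chelate, whose methylene is formylated by the DMF/MsCl Vilsmeier-type reagent and cyclises onto an ortho-OH with loss of Me2NH (one-pot deoxybenzoin isoflavone synthesis); the aryl bromide is inert and symmetry removes any regiochemical issue.

**Step 2**
Reactants: 3, 3′-bromogenistein
Product: 4, 3-(4-acetoxy-3-bromophenyl)-4-oxo-4H-chromene-5,7-diyl diacetate (5,7,4′-triacetate)
Conditions: Ac2O, pyridine, DMAP (cat.), rt
Reagents that add atoms: acetic anhydride, CC(=O)OC(C)=O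
Why: DMAP-catalysed peracetylation caps all three phenols, including the chelated 5-OH, so that no phenoxide can intercept the π-allyl-Pd intermediate in step 4, and acetates come off later without acid.

**Step 3**
Reactants: 4, triacetate bromide
Product: 5, 3-[4-acetoxy-3-(4,4,5,5-tetramethyl-1,3,2-dioxaborolan-2-yl)phenyl]-4-oxo-4H-chromene-5,7-diyl diacetate
Conditions: B2pin2, Pd(dppf)Cl2·CH2Cl2 (5 mol %), KOAc, 1,4-dioxane, 85 °C
Reagents that add atoms: bis(pinacolato)diboron, CC1(C)OB(OC1(C)C)B1OC(C)(C)C(C)(C)O1
Why: Miyaura borylation converts the aryl bromide to the aryl-Bpin under anhydrous KOAc conditions that leave aryl acetates and the chromone untouched.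

**Step 4 (key step)**
Reactants: 5, arylboronate; 6, isoprene monoxide (2-methyl-2-vinyloxirane, racemic; its stereocentre is destroyed)
Product: 7, 3-{4-acetoxy-3-[(2E)-4-hydroxy-3-methylbut-2-en-1-yl]phenyl}-4-oxo-4H-chromene-5,7-diyl diacetate
Conditions: Pd(PPh3)4 (5 mol %), 6 (2 equiv, slow addition), THF/H2O (10:1), 40 °C, no added base; aq. NH4Cl work-up; remove minor Z isomer by chromatography
Reagents that add atoms: isoprene monoxide (6), CC1(C=C)CO1 (all five carbons and the oxygen are retained)
Why: Proposed new method: Pd(0) ionises the vinyl epoxide anti to the C–O bond (Tsuji–Trost) from the favoured s-trans conformer to give a zwitterionic π-allyl-Pd alkoxide with CH2O syn and CH3 anti; the internally generated alkoxide/hydroxide activates the Bpin for transmetalation, so no external base is needed and the acetates survive; aryl–allyl reductive elimination occurs at the unsubstituted CH2 terminus rather than the fully substituted one, giving the linear (E)-allylic alcohol as its O-boronate, which hydrolyses on work-up. The closest known reactions are the base-free Pd-catalysed 1,4-coupling of organoboron reagents with vinyl epoxides (allyl–aryl Suzuki–Miyaura type) and Pd-catalysed 1,4-additions to isoprene monoxide; the E:Z ratio on this substrate is untested.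

**Step 5**
Reactants: 7, coupled triacetate
Product: 8, Vogelin E, 5,7-dihydroxy-3-{4-hydroxy-3-[(2E)-4-hydroxy-3-methylbut-2-en-1-yl]phenyl}-4H-chromen-4-one
Conditions: K2CO3, MeOH/THF, 0 °C → rt; quench with aq. NH4Cl (pH ≈ 6)
Reagents that add atoms: none
Why: Mild methanolysis (transesterification) cleaves the three aryl acetates and any residual borate ester without acid, so the allylic alcohol cannot ionise or cyclise onto the 4′-OH and the trisubstituted alkene geometry is untouched.

## Compound list

1 | phloroglucinol (benzene-1,3,5-triol) | Oc1cc(O)cc(O)c1 | starting material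
2 | 3-bromo-4-hydroxyphenylacetic acid | OC(=O)Cc1ccc(O)c(Br)c1 | starting material
3 | 3′-bromogenistein | O=c1c(-c2ccc(O)c(Br)c2)coc2cc(O)cc(O)c12 | intermediate
4 | 3′-bromogenistein 5,7,4′-triacetate | CC(=O)Oc1ccc(-c2coc3cc(OC(C)=O)cc(OC(C)=O)c3c2=O)cc1Br | intermediate
5 | 3′-Bpin genistein 5,7,4′-triacetate | CC(=O)Oc1ccc(-c2coc3cc(OC(C)=O)cc(OC(C)=O)c3c2=O)cc1B1OC(C)(C)C(C)(C)O1 | intermediate
6 | isoprene monoxide (2-methyl-2-vinyloxirane, racemic) | CC1(C=C)CO1 | starting material
7 | Vogelin E 5,7,4′-triacetate, (E) | C/C(=C\Cc1cc(-c2coc3cc(OC(C)=O)cc(OC(C)=O)c3c2=O)ccc1OC(C)=O)CO | intermediate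
8 | Vogelin E, (E) | C/C(=C\Cc1cc(-c2coc3cc(O)cc(O)c3c2=O)ccc1O)CO | target

## Summary

Total step count: 5. Longest linear sequence: 5 steps (from 1 and 2).

Steps most likely to fail, each with a fallback that changes the approach:

1. **Step 4** (E:Z ratio, slow transmetalation or protodeboronation of the ortho-acetoxy aryl-Bpin, Pd-induced isomerisation of 6, over-arylation of the product allyl borate). Fallback: set the geometry by C–H oxidation instead. Couple bromide 4 with prenyl-Bpin (α-selective Suzuki prenylation), then Riley oxidation (cat. SeO2/t-BuOOH, with NaBH4/CeCl3 if the enal forms); the ene/[2,3] mechanism delivers the E-alcohol. Then deacetylate.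
2. **Step 3** (hindered, electron-rich ortho-acetoxy aryl bromide; protodebromination or acetate loss). Fallback: invert polarity and omit boron. Use Larock-type reductive Heck coupling of the aryl halide (preferably the 3′-iodo analogue, made from 3-iodo-4-hydroxyphenylacetic acid) directly with 6 (Pd(OAc)2, HCO2Na, Bu4NCl, i-Pr2NEt, DMF), which proceeds by carbopalladation then β-alkoxide elimination.
3. **Step 1** (yield and purification of the one-pot acylation/annulation with the brominated acid). Fallback: build the core by the chalcone route. Claisen–Schmidt condensation of 2-hydroxy-4,6-bis(methoxymethoxy)acetophenone with 3-bromo-4-(methoxymethoxy)benzaldehyde, then oxidative 1,2-aryl migration (PhI(OAc)2 or Tl(NO3)3) and acid cyclisation/MOM removal to give 3.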